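The plan rests on disconnecting the C5–C10 bond shared by rings A and B together with the C4–O bond, which opens the decalin to a ten-membered (1(10)E,4E)-dienone whose only stereocentre is C3. The key step exploits the cis 3α-ester/4α-oxygen pair flanking the trans ring fusion (C5 H, C10 methyl): one acid-triggered operation protonates C1, joins C5 to C10 to form both six-membered rings, and lets the C3 angelate carbonyl capture C4, setting C4, C5 and C10 from C3. Its substrate is (3R)-3-angeloyloxygermacrone, reached from germacrone; O4 acetylation and a singlet-oxygen ene reaction at C7=C11 complete the target.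

Key step: step 5

Remark: compound 2 is racemic at C3, so its SMILES carries no descriptor there; 8 is written as its tosylate and the orthoester carbon of 9 is left undefined.

Step 1
Reactants: 1 germacrone
Product: 2 (±)-3-hydroxygermacrone
Conditions: SeO2 (20 mol%), t-BuOOH (2 equiv), CH2Cl2, 0 °C to rt
Reagents that add atoms: tert-butyl hydroperoxide, CC(C)(C)OO; selenium dioxide, O=[Se]=O (relays the oxygen)
Why: Riley-type allylic hydroxylation with catalytic SeO2 (ene reaction, then [2,3]-sigmatropic shift) should engage the most electron-rich alkene C4=C5 (C7=C11 is conjugated to the ketone and C1=C10 lies β,γ to it), take the hydrogen from the ring CH2 on the more substituted alkene carbon (C3, ahead of the C15 methyl by the usual CH2 > CH3 preference) and return the 4E alkene in the suprafacial [2,3] step, far below the temperature of the Cope rearrangement; the new C3 centre forms racemic and is reset in steps 2 and 3.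

Step 2
Reactants: 2 (±)-3-hydroxygermacrone
Product: 3 germacra-1(10)E,4E,7(11)-triene-3,8-dione
Conditions: MnO2 (activated, excess), CH2Cl2, rt
Reagents that add atoms: none
Why: Activated MnO2 oxidises allylic alcohols selectively under neutral heterogeneous conditions, so the C3 carbinol should become the C4=C5-conjugated ketone without moving the skipped C1=C10 alkene into conjugation, and the racemic centre is erased.

Step 3
Reactants: 3 germacra-1(10)E,4E,7(11)-triene-3,8-dione
Product: 4 (3R)-3-hydroxygermacrone
Conditions: (S)-Me-CBS [(S)-1-methyl-3,3-diphenyltetrahydropyrrolo[1,2-c][1,3,2]oxazaborole] (20 mol%), catecholborane (1.1 equiv), PhMe, −78 °C; then MeOH, pH 7 buffer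
Reagents that add atoms: none
Why: Corey–Bakshi–Shibata reduction, in which the C3 carbonyl binds the oxazaborolidine anti to its larger α-methylalkenyl flank (C4) and takes hydride on the face that gives 3R with the (S)-catalyst (the sense known for aryl methyl ketones and α-substituted enones), while catecholborane at −78 °C does not hydroborate the alkenes and the C8 carbonyl, buttressed by the isopropylidene group, should react more slowly.

Step 4
Reactants: 4 (3R)-3-hydroxygermacrone; 5 angelic acid
Product: 7 (3R)-3-angeloyloxygermacrone, via mixed anhydride 6 (not isolated)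
Conditions: 5, 2,4,6-Cl3C6H2COCl, Et3N, PhMe, rt; then 4, PhMe, 65 °C
Reagents that add atoms: none
Why: Yamaguchi esterification run thermally without a nucleophilic amine catalyst should transfer the angeloyl group to the C3 hydroxyl without Z to E isomerisation, acylation at oxygen leaves the 3R centre untouched, and 65 °C is well below the onset of the Cope rearrangement of the cyclodeca-1,5-diene.

Step 5
Reactants: 7 (3R)-3-angeloyloxygermacrone
Product: 10 3α-angeloyloxy-4α-hydroxyeudesm-7(11)-en-8-one, via dioxolanylium ion 8 (not isolated), via hemi-orthoester 9 (not isolated)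
Conditions: TsOH·H2O (20 mol%), H2O (5 equiv), (CF3)2CHOH, 0 °C; then aq NaHCO3
Reagents that add atoms: water, O
Why: Proposed new method: the acid protonates C1 of the C1=C10 alkene (C4=C5 is deactivated by the allylic ester, C7=C11 by conjugation), C5 bonds to the tertiary C10 centre across the ring and, as positive charge moves to C4, the angelate carbonyl oxygen closes on C4 to give acyloxonium ion 8, to which water adds at the former carbonyl carbon (9) before the hemi-orthoester opens to the 3-ester and the free 4-hydroxyl. The closest known reaction types are the acid-induced transannular cyclisation of germacrone-type 1(10),4-dienes to eudesmanes and acyloxonium participation with hydrolysis to cis hydroxy esters as in the Woodward cis-hydroxylation, which have not been coupled in one transannular event. The single C5–C10 bond closes ring B in a 6-exo-trig and ring A in a 6-endo-trig sense with respect to C4=C5, and the transient dioxolane ring forms by 5-exo capture at C4. C5 and C10 are set by the crossed chair–chair fold of the (1(10)E,4E)-diene, which gives the trans fusion with 5α-H and 10β-CH3, and C4 by anti addition across C4=C5 with oxygen delivered from the 3α-ester (4α-O, 4β-CH3). The step needs the fold in which the C3–O bond stands pseudoaxial on the face of C4 opposite the incoming C10; with 3R only the fold leading to the 5R,10R series has this geometry, and anchimeric assistance should make it the faster channel (Curtin–Hammett), whereas the other fold cannot be assisted. The ester should stay on O3 because hemi-orthoesters fused to cyclohexanes open to the axial ester and because a secondary ester is favoured over a tertiary one.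

Step 6
Reactants: 10 3α-angeloyloxy-4α-hydroxyeudesm-7(11)-en-8-one
Product: 11 4α-acetoxy-3α-angeloyloxyeudesm-7(11)-en-8-one
Conditions: Ac2O (3 equiv), Sc(OSO2CF3)3 (2 mol%), MeCN, −20 °C
Reagents that add atoms: acetic anhydride, CC(=O)OC(C)=O
Why: Lewis-acid-catalysed acylation with acetic anhydride and scandium triflate is a known way to acetylate hindered tertiary alcohols at −20 °C faster than they eliminate or a neighbouring ester migrates, and bond formation at oxygen leaves C4 and the angelate geometry unchanged.

Step 7
Reactants: 11 4α-acetoxy-3α-angeloyloxyeudesm-7(11)-en-8-one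
Product: 12 4α-acetoxy-3α-angeloyloxy-7α-hydroperoxyeudesm-11-en-8-one
Conditions: O2, tetraphenylporphyrin (1 mol%), hν (visible, >500 nm), CH2Cl2, −20 °C
Reagents that add atoms: oxygen, O=O
Why: Schenck ene reaction, in which singlet oxygen, as with pulegone-type 2-isopropylidenecyclohexanones, should attack the tetrasubstituted C7=C11 alkene rather than the electron-poor angelate and approach C7 along the axial α trajectory opposite the C14 angular methyl, where only C12/C13 methyl hydrogens are aligned with the π system (H6α is equatorial), so that C7 receives the α-hydroperoxide (7S) and the alkene moves to C11=C12.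

Compound list
1 | germacrone, (1(10)E,4E)-germacra-1(10),4,7(11)-trien-8-one | CC(C)=C1C/C=C(C)/CC/C=C(C)/CC1=O | starting material
2 | (±)-3-hydroxygermacrone, racemic (1(10)E,4E)-3-hydroxygermacra-1(10),4,7(11)-trien-8-one | CC(C)=C1C/C=C(C)/C(O)C/C=C(C)/CC1=O | intermediate
3 | (1(10)E,4E)-germacra-1(10),4,7(11)-triene-3,8-dione | CC(C)=C1C/C=C(C)/C(=O)C/C=C(C)/CC1=O | intermediate
4 | (3R)-3-hydroxygermacrone, (3R,1(10)E,4E)-3-hydroxygermacra-1(10),4,7(11)-trien-8-one | CC(C)=C1C/C=C(C)/[C@H](O)C/C=C(C)/CC1=O | intermediate
5 | angelic acid, (Z)-2-methylbut-2-enoic acid | C/C=C(/C)C(=O)O | starting material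
6 | angelic 2,4,6-trichlorobenzoic anhydride (not isolated) | C/C=C(/C)C(=O)OC(=O)c1c(Cl)cc(Cl)cc1Cl | intermediate
7 | (3R)-3-angeloyloxygermacrone, (3R,1(10)E,4E)-3-[(Z)-2-methylbut-2-enoyloxy]germacra-1(10),4,7(11)-trien-8-one | CC(C)=C1C/C=C(C)/[C@H](OC(=O)/C(C)=C\C)C/C=C(C)/CC1=O | intermediate
8 | 2-[(Z)-but-2-en-2-yl]-1,3-dioxolan-2-ylium ion bridging O3α and O4α of eudesm-7(11)-en-8-one, tosylate (not isolated) | CC(C)=C1C[C@@H]2[C@](C)(CC[C@@H](OC(/C(C)=C\C)=[O+]3)[C@]23C)CC1=O.Cc1ccc(cc1)S(=O)(=O)[O-] | intermediate
9 | 2-hydroxy-2-[(Z)-but-2-en-2-yl]-1,3-dioxolane (hemi-orthoester) bridging O3α and O4α of eudesm-7(11)-en-8-one (not isolated) | CC(C)=C1C[C@@H]2[C@](C)(CC[C@@H](OC(O)(/C(C)=C\C)O3)[C@]23C)CC1=O | intermediate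
10 | (3R,4S,5R,10R)-3α-angeloyloxy-4α-hydroxyeudesm-7(11)-en-8-one | CC(C)=C1C[C@@H]2[C@](C)(CC[C@@H](OC(=O)/C(C)=C\C)[C@@]2(C)O)CC1=O | intermediate
11 | (3R,4S,5R,10R)-4α-acetoxy-3α-angeloyloxyeudesm-7(11)-en-8-one | CC(C)=C1C[C@@H]2[C@](C)(CC[C@@H](OC(=O)/C(C)=C\C)[C@@]2(C)OC(C)=O)CC1=O | intermediate
12 | (3R,4S,5R,7S,10R)-4α-acetoxy-3α-angeloyloxy-7α-hydroperoxyeudesm-11-en-8-one | C=C(C)[C@@]1(OO)C[C@@H]2[C@](C)(CC[C@@H](OC(=O)/C(C)=C\C)[C@@]2(C)OC(C)=O)CC1=O | target

Total step count: 7. Longest linear sequence: 7 steps (1 to 12).

Steps most likely to fail

Step 5. The C4 cation may lose a proton before the ester closes on it, the allylic C3–O bond may ionise under Brønsted acid, cyclisation may run through the unassisted fold, or the angelate may isomerise within the conjugated acyloxonium ion.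

Step 1. The ene step may take its hydrogen from the C15 or C14 methyl groups instead of C3, a known tendency of (E)-alkenes in medium rings. The 4E alkene may also isomerise during the [2,3] shift, and the selenium electrophile may trigger transannular closure. The fallback keeps 1 as its starting point and moves site control from the reagent to a catalyst pocket: a panel of engineered cytochrome P450 hydroxylases (NADPH recycling, pH 8 buffer, rt), a known way to direct allylic hydroxylation of germacrane-type terpenoids, is screened for C3 hydroxylation. It comes back to the route at 2, or at 4 if a 3R-selective variant is found, and makes no compound outside the list (entry F0).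

Step 7. Singlet oxygen may attack the β face and take the axial H6β, which would move the alkene to C6=C7 and place the hydroperoxide on C11, or it may show poor facial selectivity at C7. The fallback replaces the ene reaction by enolate oxygenation with ground-state oxygen. It sets out from 11: potassium tert-butoxide (1.1 equiv, THF/t-BuOH, −40 °C) under equilibrating conditions should remove a C12 hydrogen to give the extended dienolate potassium 4α-acetoxy-3α-angeloyloxyeudesma-7,11-dien-8-olate F1, which O2 should trap at C7 from the axial α face, anti to the C14 methyl. An acetic acid quench at −78 °C returns the route at 12.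

Further compounds
F0 | step 1 | none | none
F1 | step 7 | potassium 4α-acetoxy-3α-angeloyloxyeudesma-7,11-dien-8-olate | C=C(C)C=1C[C@@H]2[C@](C)(CC[C@@H](OC(=O)/C(C)=C\C)[C@@]2(C)OC(C)=O)CC=1[O-].[K+]
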